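Read at 10 h, the four new flasks hold one charge and differ in temperature.

| flask | starting material | first nucleophile | second nucleophile | protic impurity | temperature | remark | time |
|---|---|---|---|---|---|---|---|
| noon | 27 mM | 18.9 mM | 25.6 mM | 0.68 mM | −40 °C | run made earlier |  |
| dusk | 27 mM | 18.9 mM | 25.6 mM | 1 mM | −12 °C | run made earlier |  |
| winter | 27 mM | 9.4 mM | 25.6 mM | 1.35 mM | −40 °C | run made earlier |  |
| epsilon | 27 mM | 18.9 mM | 25.6 mM | 1.35 mM | −5 °C |  | 10 h |
| eta | 27 mM | 18.9 mM | 25.6 mM | 1.35 mM | −20 °C |  | 10 h |
| alpha | 27 mM | 18.9 mM | 25.6 mM | 1.35 mM | −35 °C |  | 10 h |
| theta | 27 mM | 18.9 mM | 25.6 mM | 1.35 mM | 10 °C |  | 10 h |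

| run | time / h | target / % |
|---|---|---|
| noon | 4.00 | 6.6 |
| noon | 12.0 | 14.0 |
| noon | 15.0 | 15.0 |
| noon | 30.0 | 17.3 |
| noon | 50.0 | 18.2 |
| noon | 60.0 | 17.9 |
| noon | 72.0 | 17.9 |
| dusk | 1.00 | 26.3 |
| dusk | 1.33 | 27.3 |
| dusk | 2.00 | 27.7 |
| dusk | 3.00 | 28.4 |
| dusk | 5.00 | 27.5 |
| dusk | 8.00 | 28.1 |
| dusk | 12.0 | 28.5 |
| winter | 15.0 | 11.1 |
| winter | 30.0 | 12.1 |
| winter | 50.0 | 10.8 |
| winter | 60.0 | 10.0 |
| winter | 72.0 | 9.7 |

(each reading ± 0.3 percentage points)

- in percentages every species weighs as the starting material in it: one side product B counts as two
- steps that have been proposed: starting material + target -> side product B; second nucleophile + intermediate -> other capture product; starting material <-> intermediate; first nucleophile + intermediate -> target; starting material + protic impurity -> quenched substrate; intermediate -> side product A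

- the best flask by amount of target, in percent of the starting material charged; "all alike" if 1.5 percentage points covers them all (epsilon / eta / alpha / theta / all alike)
- amount of target at the end, in percent of the starting material charged, epsilon
- amount of target at the end, in percent of the starting material charged, eta
- amount of target at the end, in percent of the starting material charged, alpha
- amount of target at the end, in percent of the starting material charged, theta

Each target contains one first nucleophile, and first nucleophile is charged in the smaller amount, at 18.9 mM against 27 mM of starting material. Its balance gives the ceiling C, the first nucleophile charged over the starting material charged: 70.0%. The noon run, with this same amount of first nucleophile, reads 18.2% at 50.0 h, a share of C of 0.260. The dusk run reaches 28.5%, a share of 0.407. Taken as first-order rises to those readings, the first readings give a time constant τ of 8.88 h in the noon run and 0.390 h in the dusk run, so a flask near the dusk run's temperature has time to finish. This reckoning therefore carries the dusk share over to eta and puts eta at 28.5%.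

The weak link is that a share of C treats target as a final product. The winter run contradicts this: target falls from 12.1% to 9.7%, a drop of 2.4 percentage points against a scatter of 0.3 points. The proposed step that consumes target is starting material + target → side product B, so the balance is reforged. Target made equals C times the fraction of first nucleophile used, and target standing equals target made minus the side product B percentage divided by two, since side product B counts double. The dusk share then stands for eta as an estimate, while theta, at 10 °C against the dusk run's −12 °C, stays open below C.

The forecast names theta as best, with 29.5% for epsilon, 24.5% for eta, 16% for alpha and 32% for theta, on the ground that “Warming therefore helps”. Its eta lies below this reckoning's.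

The flasks give 21.1% for epsilon, 30.5% for eta, 19.4% for alpha and 5.39% for theta, so eta is best.

    starting material + target → side product B (k = 0.00750 /M/s, Ea = 46.0 kJ/mol)
    second nucleophile + intermediate → other capture product (k = 0.0620 /M/s, Ea = 55.0 kJ/mol)
    starting material ⇌ intermediate (K = 0.270, k = 2.10 × 10⁻⁴ /s, Ea = 78.0 kJ/mol, ΔH = −84.0 kJ/mol)
    first nucleophile + intermediate → target (k = 0.240 /M/s, Ea = 45.0 kJ/mol)
    starting material + protic impurity → quenched substrate (k = 0.400 /M/s, Ea = 47.0 kJ/mol)
    intermediate → side product A (k = 4.70 × 10⁻⁴ /s, Ea = 83.0 kJ/mol)
    (constants at −20 °C)

In theta, 60% of the first nucleophile remains, so the balance puts target made at 28.2%, of which 5.39% stands, while side product B has reached 45.6%. The loss of starting material + target to side product B and the back reaction of intermediate to starting material act together on what stands in theta: without the first, theta holds 35.5%, and without the second, 31.9%. The neighbour of theta charged with 100 mM of second nucleophile keeps 73% of its first nucleophile, so C gives 19.1% made, of which 5.97% stands.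

(The readings are calculated with made-up constants, and the scatter is random.)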